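The rate constants belong to no real substance; the result is computed.

Two questions stand over the flasks below, which differ in their charge of substrate: what share of what became target or isomer of the product is target at the end of the run, and what course that share takes as the charge climbs.

all flasks: partner 26.0 mM; free catalyst 1.3 mM; time 40 s

| charge | substrate |
|---|---|
| dusk | 1.5 mM |
| midnight | 4.0 mM |
| summer | 12 mM |
| autumn | 40 mM |
| noon | 120 mM |

    substrate + partner ⇌ target (K1 = 280 M⁻¹, k1 = 1.4 M⁻¹ s⁻¹)
    substrate + partner ⇌ isomer of the product (K2 = 95 M⁻¹, k2 = 0.46 M⁻¹ s⁻¹)
    target + free catalyst ⇌ isomer of the product + free catalyst, rate k3*[free catalyst]*[target] forward; the back reaction follows from the equilibrium constant (k3 = 3.4 M⁻¹ s⁻¹)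
    partner → decomposed reagent (k4 = 0.020 s⁻¹)
    free catalyst → spent catalyst (k5 = 7.1 × 10⁻⁶ s⁻¹)
    2 free catalyst ⇌ resting dimer, settled at all times (K6 = 22000 M⁻¹)

- share of target in all that became target or isomer of the product for dusk, midnight, summer, autumn, noon, in this order
- the course of these numbers from the first flask to the last (rises all the way / rises, then falls / hardly changes / falls all the way / falls, then rises)

- a step written with two of one species runs at k times the square of its concentration and takes two of it each time
- "hardly changes" means that all values lie within two and a half points (for a concentration: within two and a half percent of the largest)
- run time (dusk): 40 s

We begin with the two ends the share can take. Both forward steps run on the same product of c substrate and c partner, so fresh product comes in the ratio of their rate constants, which gives a fresh share of 75.3%, the mark of kinetic control. Product that has reached balance stands in the ratio of the equilibrium constants, which gives a balanced share of 74.7%, the mark of thermodynamic control. These stand 0.6 percentage points apart, and we call this distance, the fresh share minus the balanced share, the window.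

Next we count turnovers, the number of time constants of the move towards balance that fit into the run. Treating the catalyst charge as free, the isomerisation relaxes at k3 times c free catalyst times (1 + K1/K2), or 0.0174 s⁻¹, and the way back of step 1 adds 0.00500 s⁻¹, with step 2 returning at nearly that rate. Over 40 s that makes 0.898 turnovers, which by this estimate closes 59.3% of the window for product made at the very start, the oldest case, so we would put the floor of the share at 74.9%.

The weak link is the free catalyst. The product of K6 and the catalyst charge is 29, so the balance with resting dimer, the resting state here, leaves c free catalyst at 0.161 mM, less than the 1.3 mM charged. The relaxation falls to 0.00216 s⁻¹, slower than the way back, and the count falls to 0.286 turnovers. By the same estimate that closes 24.9% of the window and raises our floor to 75.1%. We commit to shares between this floor and the fresh share, and to a course that hardly changes.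

The forecast gives 75.17%, 75.17%, 75.16%, 75.15% and 75.13%, with the course hardly changes, on the ground that “These nearly coincide, so isomerisation can move the share very little”. It names single values where we name a range.

The simulation gives 75.2%, 75.2%, 75.2%, 75.2% and 75.1%, and the course hardly changes.

The window of 0.6 points, running from 74.7% to 75.3%, holds dusk at 75.2% and, at the other end of the row, noon at 75.1%. The share in dusk stands there because of the direct step from substrate and partner to isomer of the product, both ways: the run without it lifts the share from 75.2% to 98.6%. In noon, the same removal lifts the share from 75.1% to 98.2%.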